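**Retrosynthetic overview**
1. The dihydrochalcone is cut at the Cα–Cβ bond: Claisen–Schmidt condensation of a ring A methyl ketone (5,7-bis(benzyloxy)-2,2-dimethyl-2H-chromen-6-yl) with 2,2-dimethylchroman-6-carbaldehyde. One final hydrogenation saturates the enone and the ring A chromene C3=C4 bond and removes both benzyl groups.
2. Enabling feature: in the ring B chroman, O1 lies between the aromatic carbon C8a and the quaternary gem-dimethyl carbon C2, and the side chain sits on C6, para to C8a. Excising O1 leaves the five-membered carbocycle C2–C3–C4–C4a–C8a of a 1-methylindane, so commercial 5-bromo-1-indanone carries the whole ring B skeleton.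
3. Key disconnection O1–C8a: ring-expanding Criegee/Hock 1,2-aryl shift in the 1-methylindan-1-yl hydroperoxide (as its trifluoroacetyl perester). The C2 oxocarbenium carbon that results takes the second methyl group from Me3Al in the same flask.
4. Ring A pyran: 4-O-(1,1-dimethylpropargyl) ether of 2,4,6-trihydroxyacetophenone, then propargyl Claisen/oxa-6π cascade on the symmetric 2,6-dibenzyl ether.
5. Ring order: pyran of ring B (step 3), then pyran of ring A as a 2H-chromene (step 7); both benzene rings come from the starting materials.

Key step: step 3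

Remark: the target has no stereocentre; the chiral intermediates of the ring B line are racemic and their single stereocentre is erased in the key step. 3-Chloro-3-methylbut-1-yne, benzyl bromide and the organometallic reagents are taken as commercial.

**Step 1**
Reactants: 1 5-bromo-2,3-dihydro-1H-inden-1-one
Product: 2 rac-5-bromo-1-methyl-2,3-dihydro-1H-inden-1-ol
Conditions: MeMgBr, THF, 0 °C; H2O quench
Reagents that add atoms: methylmagnesium bromide, C[Mg]Br
Why: Grignard 1,2-addition to the aryl ketone is fast at 0 °C and leaves the aryl bromide untouched, and the new carbinol centre forms as the racemate, which is irrelevant because this carbon becomes the achiral C2 of the chroman in step 3.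

**Step 2**
Reactants: 2 rac-5-bromo-1-methyl-2,3-dihydro-1H-inden-1-ol
Product: 3 rac-5-bromo-1-hydroperoxy-1-methyl-2,3-dihydro-1H-indene
Conditions: 50% aq. H2O2 (excess), cat. H2SO4, Et2O, 0 °C → rt
Reagents that add atoms: hydrogen peroxide, OO
Why: Acid-catalysed SN1 exchange of a tertiary benzylic hydroxyl for hydroperoxyl with excess aqueous H2O2 is the standard entry to cumyl-type hydroperoxides, the dilute aqueous acid being too weak to trigger O–O heterolysis, and the stereocentre is again racemic.

**Step 3**
Reactants: 3 rac-5-bromo-1-hydroperoxy-1-methyl-2,3-dihydro-1H-indene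
Product: 6 6-bromo-2,2-dimethylchroman, via indanyl peroxytrifluoroacetate 4 (not isolated), via chromanyl ketal trifluoroacetate 5 (not isolated)
Conditions: (CF3CO)2O, CH2Cl2, −40 °C; then Me3Al (hexanes), −78 → 0 °C; H2O quench
Reagents that add atoms: trimethylaluminium, C[Al](C)C
Why: Proposed new method: trifluoroacetylation of the hydroperoxide gives perester 4, whose O–O bond should heterolyse with concerted 1,2-shift of the aryl carbon from the carbinol carbon to the proximal oxygen (Criegee rearrangement, the perester analogue of the Hock rearrangement), so that the five-membered carbocycle is enlarged to the six-membered pyran ring by formation of the O1–C8a bond and the cation is stored as ketal ester 5; Me3Al then re-ionises 5 to the chroman-2-ylium ion and transfers a methyl group to C2. The closest known reaction types are the Criegee rearrangement of tertiary peresters to alpha-acyloxy ethers and the Me3Al substitution of ketal esters through oxocarbenium ions; their merger in one flask on an indanyl hydroperoxide is the new element. The pyran ring is closed by ring expansion through a three-membered, phenonium-like bridged transition state (a formal 3-exo-tet attack of the ipso carbon on oxygen), so no Baldwin constraint applies. No stereocentre is created, because the racemic carbinol carbon of 3 becomes the achiral gem-dimethyl carbon C2. The step needs O–O instead of C–O heterolysis and aryl instead of methyl or CH2 migration: the trifluoroacetate leaving group on the distal oxygen, the pi participation of the aryl group and the para bromine, which disfavours the benzylic cation, should secure both. Methyl delivery can only occur at C2, the single electrophilic carbon of 5, and all peroxide must be consumed before Me3Al is added.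

**Step 4**
Reactants: 6 6-bromo-2,2-dimethylchroman
Product: 8 2,2-dimethylchroman-6-carbaldehyde, via aryllithium 7 (not isolated)
Conditions: n-BuLi, THF, −78 °C; DMF, −78 °C → rt; 1 M HCl
Reagents that add atoms: N,N-dimethylformamide, CN(C)C=O
Why: Bromine–lithium exchange followed by formylation of the aryllithium with DMF (Bouveault-type formylation) is reliable on electron-rich aryl bromides, and the tertiary alkyl aryl ether is inert to n-BuLi at −78 °C.

**Step 5**
Reactants: 9 1-(2,4,6-trihydroxyphenyl)ethan-1-one
Product: 10 1-{2,6-dihydroxy-4-[(2-methylbut-3-yn-2-yl)oxy]phenyl}ethan-1-one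
Conditions: 3-chloro-3-methylbut-1-yne (1.1 equiv), DBU (1.2 equiv), CuCl2·2H2O (cat.), MeCN, 0 °C
Reagents that add atoms: 3-chloro-3-methylbut-1-yne, CC(C)(Cl)C#C
Why: Copper-catalysed O-alkylation of phenols with a tertiary propargylic chloride should occur at the most acidic, non-chelated hydroxyl, here the 4-OH para to the acetyl group, because the two ortho hydroxyls are deactivated by hydrogen bonding to the carbonyl and only about one equivalent of base is used.

**Step 6**
Reactants: 10 1-{2,6-dihydroxy-4-[(2-methylbut-3-yn-2-yl)oxy]phenyl}ethan-1-one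
Product: 11 1-{2,6-bis(benzyloxy)-4-[(2-methylbut-3-yn-2-yl)oxy]phenyl}ethan-1-one
Conditions: BnBr (2.5 equiv), K2CO3, DMF, 60 °C
Reagents that add atoms: benzyl bromide, BrCc1ccccc1
Why: Williamson benzylation under forcing carbonate conditions caps both chelated ortho hydroxyls, which removes every competing phenolic oxygen from the cyclisation in step 7 and installs groups that leave in the final hydrogenation.

**Step 7**
Reactants: 11 1-{2,6-bis(benzyloxy)-4-[(2-methylbut-3-yn-2-yl)oxy]phenyl}ethan-1-one
Product: 12 1-[5,7-bis(benzyloxy)-2,2-dimethyl-2H-chromen-6-yl]ethan-1-one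
Conditions: PhNEt2, 180 °C
Reagents that add atoms: none
Why: Aromatic propargyl Claisen rearrangement to the ortho carbon, 1,5-hydrogen shift and oxa-6π electrocyclisation should give the 2,2-dimethyl-2H-chromene, and since the two ortho positions are equivalent by symmetry and only the former ether oxygen is free, a single regioisomer with O1 para to the acetyl group can form.

**Step 8**
Reactants: 12 1-[5,7-bis(benzyloxy)-2,2-dimethyl-2H-chromen-6-yl]ethan-1-one; 8 2,2-dimethylchroman-6-carbaldehyde
Product: 13 (E)-1-[5,7-bis(benzyloxy)-2,2-dimethyl-2H-chromen-6-yl]-3-(2,2-dimethylchroman-6-yl)prop-2-en-1-one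
Conditions: KOH, EtOH/THF, rt → 40 °C
Reagents that add atoms: none
Why: Claisen–Schmidt condensation of the methyl ketone with the non-enolisable aldehyde should give the chalcone, the E alkene being set by E1cB dehydration under thermodynamic control, while the benzyl ethers prevent flavanone formation.

**Step 9**
Reactants: 13 (E)-1-[5,7-bis(benzyloxy)-2,2-dimethyl-2H-chromen-6-yl]-3-(2,2-dimethylchroman-6-yl)prop-2-en-1-one
Product: 14 1-(5,7-dihydroxy-2,2-dimethylchroman-6-yl)-3-(2,2-dimethylchroman-6-yl)propan-1-one
Conditions: H2 (1 atm), 10% Pd/C, EtOAc/MeOH, rt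
Reagents that add atoms: none
Why: Heterogeneous hydrogenation over Pd/C should saturate the enone C=C and the chromene C3=C4 bonds and hydrogenolyse both benzyl ethers in one operation, while the doubly ortho-hydroxylated aryl ketone and the aryl–oxygen bonds are not reduced under these mild conditions, and no stereocentre results.

**Compound list**
1 | 5-bromo-2,3-dihydro-1H-inden-1-one (5-bromo-1-indanone) | O=C1CCc2cc(Br)ccc21 | starting material
2 | rac-5-bromo-1-methyl-2,3-dihydro-1H-inden-1-ol | CC1(O)CCc2cc(Br)ccc21 | intermediate
3 | rac-5-bromo-1-hydroperoxy-1-methyl-2,3-dihydro-1H-indene | CC1(OO)CCc2cc(Br)ccc21 | intermediate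
4 | rac-(5-bromo-1-methyl-2,3-dihydro-1H-inden-1-yl) 2,2,2-trifluoroethaneperoxoate (indanyl peroxytrifluoroacetate) | CC1(OOC(=O)C(F)(F)F)CCc2cc(Br)ccc21 | intermediate (not isolated)
5 | rac-6-bromo-2-methylchroman-2-yl trifluoroacetate (covalent form of the chroman-2-ylium trifluoroacetate ion pair) | CC1(OC(=O)C(F)(F)F)CCc2cc(Br)ccc2O1 | intermediate (not isolated)
6 | 6-bromo-2,2-dimethylchroman | CC1(C)CCc2cc(Br)ccc2O1 | intermediate
7 | (2,2-dimethylchroman-6-yl)lithium | [Li]c1ccc2OC(C)(C)CCc2c1 | intermediate (not isolated)
8 | 2,2-dimethylchroman-6-carbaldehyde | CC1(C)CCc2cc(C=O)ccc2O1 | intermediate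
9 | 1-(2,4,6-trihydroxyphenyl)ethan-1-one | CC(=O)c1c(O)cc(O)cc1O | starting material
10 | 1-{2,6-dihydroxy-4-[(2-methylbut-3-yn-2-yl)oxy]phenyl}ethan-1-one | CC(=O)c1c(O)cc(OC(C)(C)C#C)cc1O | intermediate
11 | 1-{2,6-bis(benzyloxy)-4-[(2-methylbut-3-yn-2-yl)oxy]phenyl}ethan-1-one | CC(=O)c1c(OCc2ccccc2)cc(OC(C)(C)C#C)cc1OCc1ccccc1 | intermediate
12 | 1-[5,7-bis(benzyloxy)-2,2-dimethyl-2H-chromen-6-yl]ethan-1-one | CC(=O)c1c(OCc2ccccc2)cc2c(c1OCc1ccccc1)C=CC(C)(C)O2 | intermediate
13 | (E)-1-[5,7-bis(benzyloxy)-2,2-dimethyl-2H-chromen-6-yl]-3-(2,2-dimethylchroman-6-yl)prop-2-en-1-one | CC1(C)CCc2cc(/C=C/C(=O)c3c(OCc4ccccc4)cc4c(c3OCc3ccccc3)C=CC(C)(C)O4)ccc2O1 | intermediate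
14 | 1-(5,7-dihydroxy-2,2-dimethylchroman-6-yl)-3-(2,2-dimethylchroman-6-yl)propan-1-one | CC1(C)CCc2cc(CCC(=O)c3c(O)cc4c(c3O)CCC(C)(C)O4)ccc2O1 | target

**Step count and risks**
Total step count: 9. Longest linear sequence: 6 steps (steps 1, 2, 3, 4, 8, 9); the ring A line (steps 5, 6, 7) joins at step 8.

Steps most likely to fail:

1. Step 3 (Proposed new method). After the aryl shift, the ketal ester may lose trifluoroacetic acid to an enol ether faster than methyl is transferred. Me3Al may also add to the trifluoroacetyl carbonyl instead of ionising the ketal, or the perester may ionise at carbon and collapse to an indene. Fallback with known chemistry, setting out from 1: Baeyer–Villiger oxidation (mCPBA, CF3CO2H, CH2Cl2) with the same aryl migration should give 6-bromochroman-2-one F1. Excess MeMgBr (THF, 0 °C) opens the lactone to 4-bromo-2-(3-hydroxy-3-methylbutyl)phenol F2. Acid-catalysed cyclodehydration (cat. p-TsOH, toluene, 80 °C) then closes the pyran ring, and the sequence comes back to the route at 6.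

2. Step 5. Site selectivity among the three phenolic oxygens may be poor, with over-alkylation and competing C-alkylation of the phloroglucinol nucleus. Fallback, setting out from 9, replaces innate selectivity by protecting-group control. Silylation of the unhindered, non-chelated 4-OH (TIPSCl, imidazole, DMF, 0 °C) should give 1-{2,6-dihydroxy-4-[(triisopropylsilyl)oxy]phenyl}ethan-1-one F3. Benzylation (BnBr, K2CO3, acetone, reflux) gives 1-{2,6-bis(benzyloxy)-4-[(triisopropylsilyl)oxy]phenyl}ethan-1-one F4, and desilylation (TBAF, THF, 0 °C) gives 1-[2,6-bis(benzyloxy)-4-hydroxyphenyl]ethan-1-one F5. Its only free hydroxyl is then propargylated under the conditions of step 5, and the sequence comes back to the route at 11.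

3. Step 2. The acid may dehydrate the tertiary benzylic alcohol to the indene, couple the hydroperoxide to a dialkyl peroxide, or trigger O–O heterolysis prematurely. Fallback, setting out from 1: Wittig methylenation (Ph3PCH3Br, KOtBu, THF) should give 5-bromo-1-methylidene-2,3-dihydro-1H-indene F6. Cobalt-catalysed Mukaiyama-type hydroperoxysilylation (Co(acac)2 cat., O2, Et3SiH, 1,2-dichloroethane, rt) should give the Markovnikov silyl peroxide rac-[(5-bromo-1-methyl-2,3-dihydro-1H-inden-1-yl)peroxy]triethylsilane F7. Desilylation (TBAF, AcOH, THF, 0 °C) releases the hydroperoxide, and the sequence comes back to the route at 3.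

**Further compounds**
F1 | step 3 | 6-bromochroman-2-one | O=C1CCc2cc(Br)ccc2O1
F2 | step 3 | 4-bromo-2-(3-hydroxy-3-methylbutyl)phenol | CC(C)(O)CCc1cc(Br)ccc1O
F3 | step 5 | 1-{2,6-dihydroxy-4-[(triisopropylsilyl)oxy]phenyl}ethan-1-one | CC(=O)c1c(O)cc(O[Si](C(C)C)(C(C)C)C(C)C)cc1O
F4 | step 5 | 1-{2,6-bis(benzyloxy)-4-[(triisopropylsilyl)oxy]phenyl}ethan-1-one | CC(=O)c1c(OCc2ccccc2)cc(O[Si](C(C)C)(C(C)C)C(C)C)cc1OCc1ccccc1
F5 | step 5 | 1-[2,6-bis(benzyloxy)-4-hydroxyphenyl]ethan-1-one | CC(=O)c1c(OCc2ccccc2)cc(O)cc1OCc1ccccc1
F6 | step 2 | 5-bromo-1-methylidene-2,3-dihydro-1H-indene | C=C1CCc2cc(Br)ccc21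
F7 | step 2 | rac-[(5-bromo-1-methyl-2,3-dihydro-1H-inden-1-yl)peroxy]triethylsilane | CC[Si](CC)(CC)OOC1(C)CCc2cc(Br)ccc21
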